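Time is my axis here: the question is how much homo dimer stands at 6.0 min in each flask, and whether a slow feed can move it.

| setting | delta | gamma | alpha | autumn | summer | dusk |
|---|---|---|---|---|---|---|
| starting material | 0.21 M | 0.21 M | 0.21 M | 0.21 M | 0.21 M | 0.21 M |
| second substrate | 0.21 M | 0.10 M | 0.16 M | 0.210 M | 0.210 M | 0.210 M (fed, over 5.0 min) |
| coupling partner | 0.168 M | 0.168 M | 0.168 M | 0.168 M (fed, over 5.0 min) | 0.168 M | 0.168 M |
| free catalyst | 21 mM | 21 mM | 21 mM | 21 mM | 21 mM | 21 mM |
| remark | run made earlier | run made earlier | run made earlier | all else is in the flask from the start; the feed brings no volume worth counting | everything together at the start | all else is in the flask from the start; the feed brings no volume worth counting |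
| time |  |  |  | 6.0 min | 6.0 min | 6.0 min |

- delta (time / min: homo dimer / %, target / %): 0.667: 62, 0; 1.33: 75, 0; 2.00: 80, 0; 3.00: 84, 4; 4.00: 84, 1
- gamma (time / min: homo dimer / %, target / %): 0.500: 56, 2; 0.833: 69, 1; 1.50: 77, 2; 3.00: 81, 1; 6.00: 86, 5
- alpha (time / min: homo dimer / %, target / %): 0.500: 56, 0; 0.833: 69, 1; 1.50: 78, 3; 3.00: 80, 0; 6.00: 85, 1

(standard deviation of a reading: 2 percentage points)

- in percentages every species weighs as the starting material in it: one homo dimer counts as two

1. the flask with the highest amount of homo dimer, in percent of the starting material charged ("all alike" if they lie within 1.5 percentage points) (autumn / summer / dusk / all alike)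
2. final homo dimer, as a percentage of the starting material charged, in autumn
3. final homo dimer, as a percentage of the starting material charged, in summer
4. final homo dimer, as a percentage of the starting material charged, in dusk

I turn the question round: for the flasks to come out alike, a feed must shift homo dimer by less than 1.5 percentage points. The homo dimer curves overlap, within their scatter, from 0.10 M to 0.21 M of second substrate. Coupling partner was held at one charge, so I test it indirectly.

If starting material did nothing but pair, a second-order step, the reciprocal of the fraction left would climb in a straight line from one, as chain length does in step growth. I call its slope the pairing rate. Counting everything outside homo dimer as still left, the gamma reading at 0.500 min gives 2.55 /min, with that reading's scatter. With pairing as the sole loss I reckon a ceiling of 93.9 % at 6.0 min, an estimate that carries the same scatter.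

The gamma and alpha runs read 86 % and 85 % there, a gap of 8.4 points, and the flasks stay alike if a feed closes less than 1.5 points of it. My suspect for the gap is coupling partner. Within 0.393 min half of the starting material pairs by this reckoning, far sooner than the feed ends, and by then autumn has received 7.86 % of its coupling partner. So I reckon autumn climbs toward the ceiling, while summer and dusk stay near the readings.

The forecast differs: all alike, with 85 % for summer, 85 % for dusk and 85 % for autumn, the last ranging from 68 % to 93 %: “Autumn is the uncertain one, because coupling partner was never varied”.

The flasks give 92.0 % in autumn, 85.1 % in summer and 84.5 % in dusk, so autumn stands highest.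

    starting material + coupling partner → uncatalysed product (k = 0.720 /M/min)
    starting material + free catalyst ⇌ catalyst intermediate A (K = 2.10 /M, k = 9.80 /M/min)
    coupling partner + catalyst intermediate B → free catalyst + second product (k = 9.80 /M/min)
    second substrate + free catalyst ⇌ catalyst intermediate B (K = 1.80 /M, k = 16.0 /M/min)
    2 starting material → homo dimer (k = 7.30 /M/min)
    coupling partner + catalyst intermediate A → free catalyst + target (k = 6.10 /M/min)

In summer, pairing ran with coupling partner charged from the start; uncatalysed product reached 9.11 % at 6.00 min, and homo dimer stood 8.8 points under my reckoned ceiling. In autumn, pairing ran while coupling partner trickled in; uncatalysed product reached less than in summer, 3.17 %, and homo dimer stood 1.9 points under that ceiling. For the neighbour of dusk with 0.53 M of starting material I reckon a pairing rate of 6.42 /min and a ceiling of 97.5 %, and its homo dimer stands at 92.3 %.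

The runs come from a simulation on assumed constants; scatter was added.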